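## Retrosynthetic overview
1. Benzylic C–O bond (the only stereocentre): enantioselective oxygen delivery to the Si face of Cβ of the pyranochalcone. An aldoxime serves as the water donor and leaves as a nitrile.
2. Enone C=C: Claisen–Schmidt condensation of the 6-acetylchromene with benzaldehyde.
3. Pyran O1–C2 bond: oxa-6π closure of an ortho-quinone methide made from 2',4'-dihydroxy-6'-methoxyacetophenone and prenal.
4. Ring order: ring A and ring B are bought. The pyran is the only ring formed, in the first step.

Assumption: 2',4'-dihydroxy-6'-methoxyacetophenone (1) is bought as a catalogue chemical. The facial sense of the new step is to be established on the first run, and both ligand enantiomers are commercial, so the one that gives the (S)-alcohol is used.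

## Route

**Step 1**
Reactants: 1 1-(2,4-dihydroxy-6-methoxyphenyl)ethan-1-one; 2 3-methylbut-2-enal (prenal)
Product: 4 1-(5-hydroxy-7-methoxy-2,2-dimethyl-2H-chromen-6-yl)ethan-1-one, via ortho-quinone methide 3 (not isolated)
Conditions: 2 (2 equiv), ethylenediammonium diacetate (20 mol %), xylene, reflux, 12 h
Reagents that add atoms: 3-methylbut-2-enal (2), CC(C)=CC=O
Why: Knoevenagel-type condensation at C3 (the carbon between the two hydroxyls, the most nucleophilic site) and loss of water give 3, whose oxa-6π electrocyclisation (formal [3+3] chromene annulation) closes the O1–C2 bond through the C4 oxygen because the C2 hydroxyl stays locked in its hydrogen bond to the acetyl group; no stereocentre is formed.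

**Step 2**
Reactants: 4 1-(5-hydroxy-7-methoxy-2,2-dimethyl-2H-chromen-6-yl)ethan-1-one; 5 benzaldehyde
Product: 7 (E)-1-(5-hydroxy-7-methoxy-2,2-dimethyl-2H-chromen-6-yl)-3-phenylprop-2-en-1-one, via racemic aldol adduct 6 (not isolated)
Conditions: 5 (1.2 equiv), KOH (5 equiv, 50% aq), EtOH, 0 °C to rt, 36 h; then cold 1 M HCl to pH 5
Reagents that add atoms: benzaldehyde (5), O=Cc1ccccc1
Why: Claisen–Schmidt aldol condensation with E1cB loss of water gives the thermodynamic (E)-enone, the strongly basic medium keeps the product as the open-chain phenolate so no flavanone forms, and the chromene is inert to hydroxide.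

**Step 3**
Reactants: 7 (E)-1-(5-hydroxy-7-methoxy-2,2-dimethyl-2H-chromen-6-yl)-3-phenylprop-2-en-1-one; 8 (E)-pyridine-2-carbaldehyde oxime
Product: 10 (S)-3-hydroxy-1-(5-hydroxy-7-methoxy-2,2-dimethyl-2H-chromen-6-yl)-3-phenylpropan-1-one, via oxime ether adduct 9 (not isolated)
Conditions: 8 (1.5 equiv), Sc(OTf)3 (10 mol %), t-Bu-pybox [2,6-bis(4-tert-butyl-4,5-dihydro-1,3-oxazol-2-yl)pyridine, 12 mol %] of the enantiomeric series that gives (S)-9, i-Pr2NEt (20 mol %), 4 Å MS, CH2Cl2, −20 to 0 °C, 48 h
Reagents that add atoms: (E)-pyridine-2-carbaldehyde oxime (8), O/N=C/c1ccccn1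
Why: Proposed new method: catalytic enantioselective transfer hydration of a chelating enone, in which trivalent scandium in the pybox pocket binds 7 through the C5 phenolate and the ketone oxygen (lowering the enone LUMO and holding the phenol oxygen away from Cβ, so flavanone closure is shut off) and binds 8 through its two nitrogens (blocking N-alkylation to a nitrone and leaving only the oximate oxygen free); that oxygen adds to the Si face of Cβ inside the coordination sphere and sets the (S) centre as 9, and the acidified aldoxime C–H, cis to the N–O bond, then passes to the scandium enolate carbon through a six-membered array (or to i-Pr2NEt) with N–O cleavage, so the nitrile leaves and the strongly downhill oxime-to-nitrile change makes the otherwise uphill, reversible hydration of a chalcone irreversible; the closest known reaction types are the oxa-Michael addition of oximes to enals and aliphatic enones, aldoximes used as hydroxide surrogates that collapse to nitriles, and the metal-catalysed transfer hydration of nitriles by aldoximes, which have not been joined into a one-flask asymmetric hydration of a chalcone.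

## Compound list
1 | 1-(2,4-dihydroxy-6-methoxyphenyl)ethan-1-one | CC(=O)c1c(O)cc(O)cc1OC | starting material
2 | 3-methylbut-2-enal | CC(C)=CC=O | starting material
3 | (Z)-4-acetyl-3-hydroxy-5-methoxy-2-(3-methylbut-2-en-1-ylidene)cyclohexa-3,5-dien-1-one | CC(=O)C1=C(O)/C(=C/C=C(C)C)C(=O)C=C1OC | intermediate
4 | 1-(5-hydroxy-7-methoxy-2,2-dimethyl-2H-chromen-6-yl)ethan-1-one | COc1cc2c(c(O)c1C(C)=O)C=CC(C)(C)O2 | intermediate
5 | benzaldehyde | O=Cc1ccccc1 | starting material
6 | racemic 3-hydroxy-1-(5-hydroxy-7-methoxy-2,2-dimethyl-2H-chromen-6-yl)-3-phenylpropan-1-one | COc1cc2c(c(O)c1C(=O)CC(O)c1ccccc1)C=CC(C)(C)O2 | intermediate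
7 | (E)-1-(5-hydroxy-7-methoxy-2,2-dimethyl-2H-chromen-6-yl)-3-phenylprop-2-en-1-one | COc1cc2c(c(O)c1C(=O)/C=C/c1ccccc1)C=CC(C)(C)O2 | intermediate
8 | (E)-pyridine-2-carbaldehyde oxime | O/N=C/c1ccccn1 | starting material
9 | (S)-1-(5-hydroxy-7-methoxy-2,2-dimethyl-2H-chromen-6-yl)-3-phenyl-3-({[(E)-pyridin-2-ylmethylidene]amino}oxy)propan-1-one | COc1cc2c(c(O)c1C(=O)C[C@H](O/N=C/c1ccccn1)c1ccccc1)C=CC(C)(C)O2 | intermediate
10 | (S)-3-hydroxy-1-(5-hydroxy-7-methoxy-2,2-dimethyl-2H-chromen-6-yl)-3-phenylpropan-1-one | COc1cc2c(c(O)c1C(=O)C[C@H](O)c1ccccc1)C=CC(C)(C)O2 | target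

## Step count and risks
Total step count: 3. Longest linear sequence: 3.

**Step 3 (the proposed new step) is the most likely to fail.**
- Risks: nitrile loss from 9 may be slower than retro-oxa-Michael, which would stall the reaction or erode the ee. Compound 8 may crowd the substrate off scandium. Facial control is untested.
- Fallback: known chemistry, setting out from 7 and coming back at 10.
- Copper-catalysed enantioselective conjugate borylation in water uses Cu(OH)2 (5 mol %), AcOH (6 mol %), B2pin2 (1.2 equiv) and H2O at 5 °C. The ligand is 6,6'-bis(1-hydroxy-2,2-dimethylpropyl)-2,2'-bipyridine (6 mol %), taken as the enantiomer that delivers boron to the Si face of Cβ.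
- This gives (S)-1-(5-hydroxy-7-methoxy-2,2-dimethyl-2H-chromen-6-yl)-3-phenyl-3-(4,4,5,5-tetramethyl-1,3,2-dioxaborolan-2-yl)propan-1-one F1.
- NaBO3·4H2O in THF/H2O at rt then turns C–B into C–O with retention to give 10. The free phenol and the chromene alkene tolerate both operations.
- The same material serves as the reference for assigning the configuration of the product of the new step.

**Step 1 is second.**
- Risks: the acyl-deactivated resorcinol may react slowly. Attack at C5 would give the 7-hydroxy-5-methoxy regioisomer.
- Fallback: sets out from 1 and comes back at 4, making the aryl–O–C bond first.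
- Selective O-alkylation of the free, non-chelated C4 hydroxyl with 3-chloro-3-methylbut-1-yne (K2CO3, KI, acetone, reflux) gives 1-{2-hydroxy-6-methoxy-4-[(2-methylbut-3-yn-2-yl)oxy]phenyl}ethan-1-one F2.
- Heating F2 in N,N-diethylaniline at 200 °C triggers the aromatic propargyl Claisen rearrangement to C3, which is favoured by the bond fixation of the chelated ring. A hydrogen shift and closure through 3 then give 4.

**Step 2 is third.**
- Risks: the di-ortho-substituted, phenolate-deactivated methyl ketone may condense slowly. The chalcone may isomerise to the flavanone on work-up.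
- Fallback: sets out from 4 and comes back at 7, splitting C–C formation from dehydration.
- The dianion of 4 (LiHMDS 2.2 equiv, THF, −78 °C) adds to 5, and 6 is isolated after a cold NH4Cl quench.
- MsCl (1.1 equiv) and Et3N (3 equiv) in CH2Cl2 at 0 °C convert the secondary alcohol, but not the chelated phenol, into racemic 3-(5-hydroxy-7-methoxy-2,2-dimethyl-2H-chromen-6-yl)-3-oxo-1-phenylpropyl methanesulfonate F3.
- F3 eliminates in the flask by E1cB to give 7 without strong acid or hydroxide.

## Further compounds
F1 | step 3 | (S)-1-(5-hydroxy-7-methoxy-2,2-dimethyl-2H-chromen-6-yl)-3-phenyl-3-(4,4,5,5-tetramethyl-1,3,2-dioxaborolan-2-yl)propan-1-one | COc1cc2c(c(O)c1C(=O)C[C@H](B1OC(C)(C)C(C)(C)O1)c1ccccc1)C=CC(C)(C)O2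
F2 | step 1 | 1-{2-hydroxy-6-methoxy-4-[(2-methylbut-3-yn-2-yl)oxy]phenyl}ethan-1-one | CC(=O)c1c(O)cc(OC(C)(C)C#C)cc1OC
F3 | step 2 | racemic 3-(5-hydroxy-7-methoxy-2,2-dimethyl-2H-chromen-6-yl)-3-oxo-1-phenylpropyl methanesulfonate | COc1cc2c(c(O)c1C(=O)CC(OS(C)(=O)=O)c1ccccc1)C=CC(C)(C)O2
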